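**Retrosynthetic overview**

1. Numbering (also used for the open-chain compounds): ring C1 (CMe2), C2 (Cl), C3, C4, C5, C6 (Br), ring alkene C4=C5, side chain C7 (Cl) and C8 (Br) on C5. The plan rests on the C1–C6 bond of the cyclohexene ring, where a quaternary carbon meets a CHBr carbon with a chloride next door at C2, the mark of a chloronium-type cation–olefin closure.
2. C7–Cl is installed last by ene-type chlorination of an exocyclic C5=C7 alkene, which also moves the alkene to C4=C5.
3. Key disconnection: C1–C6 (the only ring, closed once) together with C8–Br, by ionising the tertiary alcohol of an open-chain (S)-chlorohydrin (E)-bromodiene so that C6 closes onto C1 and bromide caps the allyl cation.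
4. The chlorohydrin comes from an α-chloro ester and methylmagnesium bromide; the C2 chloride is set by enamine-catalysed α-chlorination of an aldehyde.
5. The (E)-bromodiene is fixed in the first step by copper-catalysed anti-vinylmagnesiation of propargyl alcohol and bromination; C1–C3 are added by allylic coupling with a three-carbon acetal Grignard reagent.

Key step: step 9

Assumption: in step 5 the (2R,5R) antipode of 2,5-diphenylpyrrolidine is taken to give the (2S) aldehyde; if the sense is the opposite on this substrate, the (2S,5S) antipode is used with no other change.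

**Route**

Step 1
Reactants: 1 prop-2-yn-1-ol; 2 vinylmagnesium bromide
Product: 4 (2Z)-2-(bromomethylidene)but-3-en-1-ol, via magnesium chelate 3 (not isolated)
Conditions: 2 (2.5 equiv), CuI (10 mol %), THF, −10 °C → rt; then N-bromosuccinimide, −78 → 0 °C; aq NH4Cl
Reagents that add atoms: N-bromosuccinimide, BrN1C(=O)CCC1=O
Why: Copper-catalysed anti-carbomagnesiation of the propargylic alkoxide puts vinyl on C5 and magnesium on C6 inside a five-membered chelate, and bromination of that alkenyl Grignard reagent with retention leaves bromine cis to C4 and trans to vinyl, which is the (E)-bromodiene geometry the key step needs.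

Step 2
Reactants: 4 (2Z)-2-(bromomethylidene)but-3-en-1-ol
Product: 5 (1Z)-1-bromo-2-(bromomethyl)buta-1,3-diene
Conditions: CBr4, PPh3, CH2Cl2, 0 °C; used at once
Reagents that add atoms: carbon tetrabromide, BrC(Br)(Br)Br
Why: Appel bromination of a primary allylic alcohol under neutral conditions, an SN2 displacement at C4 that does not touch the alkenyl bromide or its geometry.

Step 3
Reactants: 5 (1Z)-1-bromo-2-(bromomethyl)buta-1,3-diene; 6 [2-(1,3-dioxan-2-yl)ethyl]magnesium bromide
Product: 7 2-[(4E)-5-bromo-4-ethenylpent-4-en-1-yl]-1,3-dioxane
Conditions: 6 (1.3 equiv, THF solution, added fast), Li2CuCl4 (3 mol %), THF, −78 → −20 °C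
Reagents that add atoms: none
Why: Copper-catalysed cross-coupling of a primary alkyl Grignard reagent with a primary allylic bromide; in THF at low temperature with fast addition the dialkylcuprate pathway should deliver the alkyl group to C4 (SN2) and not to the bromine-bearing C6, and the alkenyl bromide does not react under these conditions.

Step 4
Reactants: 7 2-[(4E)-5-bromo-4-ethenylpent-4-en-1-yl]-1,3-dioxane
Product: 8 (5E)-6-bromo-5-ethenylhex-5-enal
Conditions: 1 M HCl (aq), THF, 40 °C
Reagents that add atoms: water, O
Why: Acid-catalysed hydrolysis of the cyclic acetal frees the C1 aldehyde without affecting the bromodiene.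

Step 5
Reactants: 8 (5E)-6-bromo-5-ethenylhex-5-enal
Product: 9 (2S,5E)-6-bromo-2-chloro-5-ethenylhex-5-enal
Conditions: (2R,5R)-2,5-diphenylpyrrolidine (10 mol %), N-chlorosuccinimide, CH2Cl2, −20 °C → rt; used crude
Reagents that add atoms: N-chlorosuccinimide, ClN1C(=O)CCC1=O
Why: Enamine-catalysed electrophilic α-chlorination of an aldehyde, in which the C2-symmetric pyrrolidine shields one face of the (E)-enamine so that chlorine reaches C2 under catalyst control to give the (S) chloride; the enamine is far more nucleophilic than the bromodiene.

Step 6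
Reactants: 9 (2S,5E)-6-bromo-2-chloro-5-ethenylhex-5-enal
Product: 10 (2S,5E)-6-bromo-2-chloro-5-ethenylhex-5-enoic acid
Conditions: NaClO2, NaH2PO4, 2-methylbut-2-ene, t-BuOH/H2O, 0 °C
Reagents that add atoms: sodium chlorite, [Na+].[O-]Cl=O
Why: Pinnick oxidation under buffered conditions turns the configurationally labile α-chloro aldehyde into the stable acid without enolisation, the alkene scavenger taking up the hypochlorous acid that would otherwise attack the diene.

Step 7
Reactants: 10 (2S,5E)-6-bromo-2-chloro-5-ethenylhex-5-enoic acid
Product: 11 methyl (2S,5E)-6-bromo-2-chloro-5-ethenylhex-5-enoate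
Conditions: Me3SiCHN2, toluene/MeOH, 0 °C
Reagents that add atoms: trimethylsilyldiazomethane, C[Si](C)(C)C=[N+]=[N-]
Why: Esterification with trimethylsilyldiazomethane is neutral and fast, so the α-chloro stereocentre should not epimerise.

Step 8
Reactants: 11 methyl (2S,5E)-6-bromo-2-chloro-5-ethenylhex-5-enoate; 12 methylmagnesium bromide
Product: 14 (3S,6E)-6-(bromomethylidene)-3-chloro-2-methyloct-7-en-2-ol, via chloro ketone 13 (not isolated)
Conditions: 12 (3 equiv), THF/Et2O, −78 → −20 °C; aq NH4Cl at −20 °C
Reagents that add atoms: none
Why: Double Grignard addition to the ester through ketone 13 builds the tertiary alcohol at C1 while the C2 chloride is a spectator, a standard way to chlorohydrins of this type, and the cold quench prevents the magnesium alkoxide from closing to the epoxide.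

Step 9
Reactants: 14 (3S,6E)-6-(bromomethylidene)-3-chloro-2-methyloct-7-en-2-ol
Product: 15 (1S,3S,4E)-3-bromo-4-(2-bromoethylidene)-1-chloro-2,2-dimethylcyclohexane
Conditions: HBr (anhydrous, 1.2 equiv), (CF3)2CHOH/CH2Cl2, −30 → 0 °C
Reagents that add atoms: hydrogen bromide, Br
Why: Proposed new method: protonation of the tertiary hydroxyl in the strongly ionising, weakly nucleophilic medium and loss of water should give the C1 cation, held as a chloronium-type bridge by the C2 chlorine, which C6 of the bromodiene attacks to form the C1–C6 bond; the C5–C7–C8 allyl cation that results is capped by bromide at the primary C8 terminus, capture at C5 being reversible. The closest known reaction type is the stereospecific halonium polyene cyclisation started by solvolysis of an enantioenriched vicinal dihalide (tertiary leaving group, neighbouring halogen holding the configuration) in hexafluoroisopropanol. The single ring closes in a 6-endo-trig mode through a chair. C2 is not touched by the ionisation and keeps its (S) configuration, and the new C6 centre is set by that chair, in which the C2 chlorine sits equatorial and the bromine, cis to C4 on the (E)-alkene, is forced axial and therefore trans to chlorine. The step needs attack through the bromine-bearing carbon, which is favoured because only that mode gives a six-membered ring and a tertiary allyl cation, and it needs the (E) exocyclic alkene, which follows from the s-trans conformer of the diene. The acid itself supplies the bromide, so no second nucleophile competes for the allyl cation.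

Step 10
Reactants: 15 (1S,3S,4E)-3-bromo-4-(2-bromoethylidene)-1-chloro-2,2-dimethylcyclohexane
Product: 16 (4S,6R)-6-bromo-1-[(1S)-2-bromo-1-chloroethyl]-4-chloro-5,5-dimethylcyclohex-1-ene
Conditions: Ca(OCl)2, CO2 (solid), CH2Cl2/H2O, 0 °C
Reagents that add atoms: calcium hypochlorite, [Ca+2].[O-]Cl.[O-]Cl
Why: Ene-type allylic chlorination with hypochlorous acid in a two-phase system, in which electrophilic chlorine adds to the less substituted C7 of the (E) C5=C7 alkene from the face anti to the axial C6–Br bond, which sets C7 as (S), and loss of the axial C4 hydrogen from the C5 cation moves the alkene into the ring (the equatorial C6 hydrogen is not aligned).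

**Compound list**

1 | prop-2-yn-1-ol (propargyl alcohol) | OCC#C | starting material
2 | vinylmagnesium bromide | C=C[Mg]Br | starting material
3 | 4-ethenyl-2,5-dihydro-1,2-oxamagnesole (chelated alkenylmagnesium alkoxide, Mg on C6 cis to the CH2O carbon) | C=CC1=C[Mg]OC1 | intermediate
4 | (2Z)-2-(bromomethylidene)but-3-en-1-ol (Br cis to CH2OH, trans to vinyl) | OC/C(C=C)=C\Br | intermediate
5 | (1Z)-1-bromo-2-(bromomethyl)buta-1,3-diene | BrC/C(C=C)=C\Br | intermediate
6 | [2-(1,3-dioxan-2-yl)ethyl]magnesium bromide | Br[Mg]CCC1OCCCO1 | starting material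
7 | 2-[(4E)-5-bromo-4-ethenylpent-4-en-1-yl]-1,3-dioxane | C1(CCC/C(C=C)=C\Br)OCCCO1 | intermediate
8 | (5E)-6-bromo-5-ethenylhex-5-enal | O=CCCC/C(C=C)=C\Br | intermediate
9 | (2S,5E)-6-bromo-2-chloro-5-ethenylhex-5-enal | O=C[C@@H](Cl)CC/C(C=C)=C\Br | intermediate
10 | (2S,5E)-6-bromo-2-chloro-5-ethenylhex-5-enoic acid | OC(=O)[C@@H](Cl)CC/C(C=C)=C\Br | intermediate
11 | methyl (2S,5E)-6-bromo-2-chloro-5-ethenylhex-5-enoate | COC(=O)[C@@H](Cl)CC/C(C=C)=C\Br | intermediate
12 | methylmagnesium bromide | C[Mg]Br | starting material
13 | (3S,6E)-7-bromo-3-chloro-6-ethenylhept-6-en-2-one | CC(=O)[C@@H](Cl)CC/C(C=C)=C\Br | intermediate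
14 | (3S,6E)-6-(bromomethylidene)-3-chloro-2-methyloct-7-en-2-ol (open-chain (S)-chlorohydrin, Br cis to the C4 chain) | CC(C)(O)[C@@H](Cl)CC/C(C=C)=C\Br | intermediate
15 | (1S,3S,4E)-3-bromo-4-(2-bromoethylidene)-1-chloro-2,2-dimethylcyclohexane (Cl and ring Br trans, CH2Br cis to the ring CH2) | CC1(C)[C@@H](Cl)CC/C(=C\CBr)[C@@H]1Br | intermediate
16 | (4S,6R)-6-bromo-1-[(1S)-2-bromo-1-chloroethyl]-4-chloro-5,5-dimethylcyclohex-1-ene | CC1(C)[C@@H](Cl)CC=C([C@H](Cl)CBr)[C@@H]1Br | target

**Step count**

Total steps: 10. Longest linear sequence: 10 steps (from 1 to 16).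

**Steps most likely to fail**

Step 9 (new method). The chlorine at C2 withdraws electron density from C1, so ionisation may be slow enough for hydrobromination of the diene or a hydride shift from C2 to win. The bromoalkene may also be too weak a nucleophile, so that the cation only loses a proton or collects bromide. The allylic C6–Br bond of the product may ionise in the medium and erode the trans relation.

Fallback with known chemistry, giving up the enantiospecific ionisation: it sets out from 14. K2CO3 in MeOH should close the chlorohydrin to the epoxide (3R)-3-[(3E)-4-bromo-3-ethenylbut-3-en-1-yl]-2,2-dimethyloxirane F1. Oxygen transfer to PPh3 with catalytic CH3ReO3 should give the trisubstituted alkene (3E)-3-(bromomethylidene)-7-methylocta-1,6-diene F2. Chlorodiethylsulfonium hexachloroantimonate, Et2SCl·SbCl6, in nitromethane at −25 °C is the established reagent for chloronium-induced polyene cyclisation. It should close the same chair from the alkene, with the allyl cation taking chloride from the counter-ion, to give the racemic allylic chloride 3-bromo-1-chloro-4-(2-chloroethylidene)-2,2-dimethylcyclohexane F3. Finkelstein exchange of the primary allylic chloride with LiBr in acetone then gives racemic 15. Preparative HPLC on a chiral stationary phase separates 15 from its enantiomer (1R,3R,4E)-3-bromo-4-(2-bromoethylidene)-1-chloro-2,2-dimethylcyclohexane F4. The fallback comes back to the route at 15.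

Step 10. Chlorine may be delivered to C7 from the face syn to the C6 bromine, giving the C7 epimer. The C6 bromine may bridge to the C5 cation and migrate, or the C6 proton may be lost instead of the C4 proton. The alkene, deactivated by two allylic bromides, may react so slowly that chlorohydrin formation takes over.

Fallback, setting C7 by reagent control: it sets out from 15. A Schenck ene reaction with singlet oxygen (O2, tetraphenylporphyrin, light, CH2Cl2) should take the C4 hydrogen from the more substituted side of the alkene. This gives the allylic hydroperoxide (4S,6S)-6-bromo-1-(2-bromo-1-hydroperoxyethyl)-4-chloro-5,5-dimethylcyclohex-1-ene F5 with the alkene at C4=C5. PPh3 reduces it to the allylic alcohol (4S,6S)-6-bromo-1-(2-bromo-1-hydroxyethyl)-4-chloro-5,5-dimethylcyclohex-1-ene F6 as a mixture of C7 epimers. Dess–Martin oxidation gives the enone 2-bromo-1-[(4S,6S)-6-bromo-4-chloro-5,5-dimethylcyclohex-1-en-1-yl]ethan-1-one F7. Corey–Bakshi–Shibata reduction, with the oxazaborolidine antipode that delivers the (7R) carbinol, gives (4S,6S)-6-bromo-1-[(1R)-2-bromo-1-hydroxyethyl]-4-chloro-5,5-dimethylcyclohex-1-ene F8. Appel chlorination (PPh3, CCl4) with inversion then gives 16, where the fallback comes back to the route.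

Step 3. The organocopper species may attack the bromine-bearing C6 (SN2′) and destroy the alkenyl bromide. Bromide ion may also scramble the geometry of 5 by reversible allylic transposition before coupling.

Fallback, replacing the copper coupling by SN2 alkylation of a stabilised carbanion and a one-carbon homologation: it sets out from 5. Alkylation of the lithium enolate of ethyl acetate (lithium diisopropylamide, THF, −78 °C) should give ethyl (4E)-5-bromo-4-ethenylpent-4-enoate F9. Diisobutylaluminium hydride at −78 °C reduces it to (4E)-5-bromo-4-ethenylpent-4-enal F10. Wittig reaction with methoxymethylenetriphenylphosphorane (from the phosphonium chloride and potassium tert-butoxide) gives the enol ether (5E)-6-bromo-5-ethenyl-1-methoxyhexa-1,5-diene F11. Hydrolysis with dilute aqueous HCl in THF gives aldehyde 8, where the fallback comes back to the route.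

**Further compounds**

F1 | step 9 | (3R)-3-[(3E)-4-bromo-3-ethenylbut-3-en-1-yl]-2,2-dimethyloxirane | CC1(C)O[C@@H]1CC/C(C=C)=C\Br
F2 | step 9 | (3E)-3-(bromomethylidene)-7-methylocta-1,6-diene | CC(C)=CCC/C(C=C)=C\Br
F3 | step 9 | racemic (1S,3S,4E)-3-bromo-1-chloro-4-(2-chloroethylidene)-2,2-dimethylcyclohexane (one enantiomer drawn) | CC1(C)[C@@H](Cl)CC/C(=C\CCl)[C@@H]1Br
F4 | step 9 | (1R,3R,4E)-3-bromo-4-(2-bromoethylidene)-1-chloro-2,2-dimethylcyclohexane, the enantiomer of 15 | CC1(C)[C@H](Cl)CC/C(=C\CBr)[C@H]1Br
F5 | step 10 | (4S,6S)-6-bromo-1-(2-bromo-1-hydroperoxyethyl)-4-chloro-5,5-dimethylcyclohex-1-ene, both C7 epimers | CC1(C)[C@@H](Cl)CC=C(C(OO)CBr)[C@@H]1Br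
F6 | step 10 | (4S,6S)-6-bromo-1-(2-bromo-1-hydroxyethyl)-4-chloro-5,5-dimethylcyclohex-1-ene, both C7 epimers | CC1(C)[C@@H](Cl)CC=C(C(O)CBr)[C@@H]1Br
F7 | step 10 | 2-bromo-1-[(4S,6S)-6-bromo-4-chloro-5,5-dimethylcyclohex-1-en-1-yl]ethan-1-one | CC1(C)[C@@H](Cl)CC=C(C(=O)CBr)[C@@H]1Br
F8 | step 10 | (4S,6S)-6-bromo-1-[(1R)-2-bromo-1-hydroxyethyl]-4-chloro-5,5-dimethylcyclohex-1-ene | CC1(C)[C@@H](Cl)CC=C([C@@H](O)CBr)[C@@H]1Br
F9 | step 3 | ethyl (4E)-5-bromo-4-ethenylpent-4-enoate | CCOC(=O)CC/C(C=C)=C\Br
F10 | step 3 | (4E)-5-bromo-4-ethenylpent-4-enal | O=CCC/C(C=C)=C\Br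
F11 | step 3 | (5E)-6-bromo-5-ethenyl-1-methoxyhexa-1,5-diene, E/Z mixture at the enol ether | COC=CCC/C(C=C)=C\Br
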